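## The problem

The target 22 is a 1,1'-linked binaphthalene without stereocentres. Unit A, read as 3,8-dihydroxy-1-methoxy-6-methylnaphthalen-4-yl (atoms A1 to A8a), is joined through A4 to B1 of unit B, read as 4,6-dihydroxy-5-methoxy-2-methylnaphthalen-1-yl (atoms B1 to B8a). The A4–B1 bond is flanked by the A3 oxygen, the A5 peri hydrogen, the B2 methyl group and the B8 peri hydrogen, so joining two finished naphthalenes there is hard; the axis is a potential stereogenic element, but no descriptor is drawn and nothing in the molecule could control it, so there is no stereochemical relay to plan. Six oxygen atoms must be told apart: A1 and B5 are methyl ethers, A3, A8, B4 and B6 are free phenols, and B5 sits between two of them. The free tetraol is an electron-rich, peri-oxygenated naphthol that will not survive oxidants or hot Lewis acids, so the phenols must stay masked until a last, neutral step. The feature that opens a short route lies in ring R of unit B (B1, B2, B3, B4, B4a, B8a): the aryl-bearing B1 and the methyl-bearing B2 are adjacent and correspond to the two sp carbons of a 1-arylpropyne, while B3, B4, B4a and B8a correspond to an arylacetaldehyde with B3 as the aldehyde carbon and the oxygen already on the alpha carbon B4. In that aldehyde the ring can close only at B8a, because the other ortho position is B5 with its methoxy group, and B8a lies para to the B6 oxygen.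

## Retrosynthesis

**22 from 21.** The last cut removes the four O-benzyl groups at A3, A8, B4 and B6. One protecting group for all four phenols means one neutral hydrogenolysis at the end; mixed ester and ether protection would add separate cleavage steps. The two methyl ethers must therefore be in place before the rings are joined. The forward step only has to leave the methyl ethers and the naphthalene rings untouched.

**21 from 13 and 20.** Ring R is opened at B2–B3 and B1–B8a. The neighbouring cut, A4–B1, would require two complete naphthalenes and a cross-coupling at a fully ortho-blocked position. The chosen cut instead turns the hindered biaryl bond into the unhindered aryl–alkyne bond of 13, and reduces unit B to the benzene-level aldehyde 20. The forward reaction asks four things: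
- the alkyne must add with its methyl-bearing carbon to the aldehyde;
- the arene must close at B8a;
- the dihydronaphthalene must aromatize with the B4 oxygen retained;
- four benzyl ethers must survive the Lewis acid.

**13 from 11 and 12; 11 from 10.** The A4–C(sp) bond is cut back to iodide 11 and propyne 12, and the A4–I bond back to the triether 10. A4 is the alpha position ortho and para to the two alkoxy groups of its ring, so halogenation should find it without a free phenol as director. A benzyl ether at A3 (not an ester) keeps this ring activated, avoids a deprotection and reprotection pair, and falls with the other benzyl groups at the end.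

**10 from 9; 9 from 7.** The A8 O-benzyl bond is cut, then the A5–A8 ring is taken back to the tetralone 7. The A8 oxygen is thus a ketone until late and is automatically distinct from the A1 and A3 oxygens. The forward dehydrogenation must spare an electron-rich arene and a benzyl ether.

**7 from 6; 6 from 5.** The A1 O-methyl and A3 O-benzyl bonds are cut in this order because in 5 the future A1 hydroxyl is hydrogen-bonded to the peri ketone and the future A3 hydroxyl is not. The free hydroxyl is benzylated first and the chelated one methylated second, which settles the A1/A3 distinction at the cost of two simple steps.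

**5 from 4; 4 from 1 and 2 through 3.** Ring P is cut at A4–A4a (an aldol bond) back to the fused pyranone 4, which is the dehydrated form of the tetraketone 3 made from dione 1 and the acylketene released from 2. Two steps build a bicyclic resorcinol with both phenols free and differentiated, from commercial materials. The forward ring transformation must outrun cleavage of the acyl side chain.

**20 from 18, 17, 16, 15 and 14.** The aldehyde carbon B3 comes from cleavage of the terminal alkene of 18. The B4 O-benzyl bond leads back to allylic alcohol 17, the B3–B4 bond to vinyl addition onto aldehyde 16, and the B5 methyl and B6 benzyl ethers to 15 and the catechol aldehyde 14. Each step is a standard operation; the only selectivity needed is alkylation of 14 at the oxygen remote from the formyl group.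

## Roads not taken

**Alternative 1:** This road cuts A4–A4a of ring P and carries unit B in as a naphthylmethyl group on the fused pyranone A2. Hydroxide would open A2 to an enolized tetraketone whose benzylic carbon A4 condenses with the ring carbonyl at A4a, giving the resorcinol tetralone A1.
- Merits: the biaryl bond never has to be made between two rings, since it starts as an sp3 carbon–aryl bond. The ring transformation is the one used in step 2 of the chosen route, and its two phenols are distinguished by the same hydrogen bond.
- Weak points: the nucleophile is now a hindered methylene next to a 2-methylnaphthyl group instead of a methyl group, so the aldol should compete poorly with side-chain cleavage. Unit B must first be built as a complete naphthalene with a one-carbon handle at B1. After the key step five operations remain on the biaryl, including dehydrogenation of the tetralone next to the axis.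
- Comparison: on precedent this road is ahead, since no step leaves known reaction types, whereas step 14 extends a known annulation to an alpha-alkoxy aldehyde. The chosen plan sets against this its convergence: ring R and the biaryl connection form together from a benzene-level aldehyde, and one step follows.

**Alternative 2:** This road cuts A4–A4a and A1–A8a by an aryne acyl-alkylation; ring P would close afterwards by Claisen condensation. Fluoride would generate the aryne from silylaryl triflate A4, the enolate of ketoester A5 would add at the aryne carbon remote from the benzyloxy group, and transfer of the acetyl group would give A3.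
- Merits: it is convergent and mild, and ring P would arrive fully aromatic as a 1,3-diol, with no tetralone to dehydrogenate.
- Weak points: a tertiary, heavily hindered alpha-naphthyl enolate must add to the aryne. A5 again needs a finished unit B and an arylation at B1. After ring closure the A1 and A3 hydroxyls are both free and both hindered, so methylation of A1 alone is not secured. A4 itself takes several steps.
- Comparison: in oxidation-state economy for unit A this road is better, since it would replace steps 2 to 5 of the chosen route. The chosen plan sets against it a settled A1/A3 distinction before the union and no separate synthesis of unit B.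

**Alternative 3:** This road cuts A1–A2 and A3–A4. Benzocyclobutenone A7 would open thermally to an o-quinoid ketene methide that adds siloxyalkyne A8 across A1 and A4, giving A6 with a free A1 hydroxyl and a silylated A3 oxygen.
- Merits: the two oxygens of ring P emerge chemically distinct from the key step itself, which is the best answer to the A1/A3 problem among all four plans. The regiochemistry of ynol ether additions to such ketenes is reliable, and the conditions are neutral.
- Weak points: A7 is a strained ketone carrying the bulky unit B on its sp3 carbon. Making it needs an aryne cycloaddition and an alpha-arylation with a hindered unit B halide, after a separate unit B synthesis. The bulky group must rotate outward in the ring opening, and three steps follow.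
- Comparison: in oxygen differentiation this road is better than the chosen one, which spends steps 3 and 4 on it. The chosen plan offers much shorter access to both partners and makes ring R of unit B in the coupling step.

Key step: step 14

Assumption: the A4–B1 axis is drawn without a descriptor, so 22 is made racemic about this axis and no atroposelective step is planned.

## Route

Step 1
Reactants: 1 5-methylcyclohexane-1,3-dione; 2 2,2,6-trimethyl-4H-1,3-dioxin-4-one
Product: 4 2,7-dimethyl-7,8-dihydro-4H-chromene-4,5(6H)-dione (racemic), via open-chain tetraketone 3 (not isolated)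
Conditions: 2 (1.2 equiv), DMAP (10 mol%), PhMe, 100 °C; then TsOH·H2O (20 mol%), reflux, Dean–Stark
Reagents that add atoms: none
Why: Thermolysis of 2 releases acetylketene, which acetoacetylates the enolized dione at C2 (O-acylation and DMAP-mediated O-to-C acyl migration) to give 3; acid-catalysed cyclodehydration of the enolized tricarbonyl array then closes the 4-pyranone, the established access to 5-oxotetrahydrochromones from cyclohexane-1,3-diones.

Step 2
Reactants: 4 2,7-dimethyl-7,8-dihydro-4H-chromene-4,5(6H)-dione
Product: 5 6,8-dihydroxy-3-methyl-3,4-dihydronaphthalen-1(2H)-one (racemic)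
Conditions: KOH (2 M aq.), 70 °C; then HCl (aq.) to pH 2
Reagents that add atoms: none
Why: Hydroxide adds to C2 of the pyranone and opens it to the enolized tetraketone, whose terminal methyl carbanion condenses with the ring carbonyl (intramolecular aldol condensation) and the new ring aromatizes to the resorcinol, a Collie-type pyranone-to-resorcinol ring transformation. The C3 methyl stereocentre is racemic and is erased in step 5.

Step 3
Reactants: 5 6,8-dihydroxy-3-methyl-3,4-dihydronaphthalen-1(2H)-one
Product: 6 6-(benzyloxy)-8-hydroxy-3-methyl-3,4-dihydronaphthalen-1(2H)-one (racemic)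
Conditions: BnBr (1.05 equiv), K2CO3 (1.1 equiv), acetone, reflux
Reagents that add atoms: benzyl bromide, BrCc1ccccc1
Why: Williamson etherification; the C8 hydroxyl is hydrogen-bonded to the peri ketone and much less nucleophilic, so one equivalent of benzyl bromide should alkylate the C6 hydroxyl selectively, as with 2,4-dihydroxyaryl ketones.

Step 4
Reactants: 6 6-(benzyloxy)-8-hydroxy-3-methyl-3,4-dihydronaphthalen-1(2H)-one
Product: 7 6-(benzyloxy)-8-methoxy-3-methyl-3,4-dihydronaphthalen-1(2H)-one (racemic)
Conditions: MeI (3 equiv), K2CO3, DMF, 50 °C
Reagents that add atoms: iodomethane, CI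
Why: With C6 capped, the chelated C8 phenol is methylated under more forcing Williamson conditions; K2CO3 is too weak to enolize the ketone, so C-methylation is not expected.

Step 5
Reactants: 7 6-(benzyloxy)-8-methoxy-3-methyl-3,4-dihydronaphthalen-1(2H)-one
Product: 9 6-(benzyloxy)-8-methoxy-3-methylnaphthalen-1-ol, via alpha-phenylselanyl ketone 8 (not isolated)
Conditions: LiN(iPr)2 (1.1 equiv), THF, −78 °C; PhSeCl; then H2O2 (30% aq.), pyridine, CH2Cl2, 0 °C → rt
Reagents that add atoms: none
Why: Reich selenenylation of the lithium enolate, oxidation to the selenoxide and syn-elimination give the naphthalen-1(4H)-one, which tautomerizes at once to the naphthol. The electrophile should add trans to the C3 methyl group, which places selenium syn to the C3 hydrogen as the elimination requires.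

Step 6
Reactants: 9 6-(benzyloxy)-8-methoxy-3-methylnaphthalen-1-ol
Product: 10 1,6-bis(benzyloxy)-8-methoxy-3-methylnaphthalene
Conditions: BnBr, K2CO3, DMF, 60 °C
Reagents that add atoms: benzyl bromide, BrCc1ccccc1
Why: Williamson etherification of the peri-hydrogen-bonded naphthol in a dipolar aprotic solvent.

Step 7
Reactants: 10 1,6-bis(benzyloxy)-8-methoxy-3-methylnaphthalene
Product: 11 3,8-bis(benzyloxy)-4-iodo-1-methoxy-6-methylnaphthalene
Conditions: NIS (1.05 equiv), MeCN, 0 °C, dark
Reagents that add atoms: N-iodosuccinimide, O=C1CCC(=O)N1I
Why: Electrophilic aromatic iodination; A4 is an alpha position activated by the ortho benzyloxy and para methoxy groups of its own ring, whereas A2 is a flanked beta site and A5 and A7 are each activated by a single alkoxy group, in line with the 4-selective substitution of 1,3-dimethoxynaphthalene.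

Step 8
Reactants: 11 3,8-bis(benzyloxy)-4-iodo-1-methoxy-6-methylnaphthalene; 12 propyne
Product: 13 3,8-bis(benzyloxy)-1-methoxy-6-methyl-4-(prop-1-yn-1-yl)naphthalene
Conditions: propyne (1 M in THF, 3 equiv), PdCl2(PPh3)2 (5 mol%), CuI (10 mol%), Et3N, THF, 50 °C, sealed tube
Reagents that add atoms: none
Why: Sonogashira coupling; the iodide compensates for the electron-rich, ortho-substituted ring, and the sealed vessel keeps the volatile alkyne in solution.

Step 9
Reactants: 14 2,3-dihydroxybenzaldehyde
Product: 15 3-(benzyloxy)-2-hydroxybenzaldehyde
Conditions: NaH (2.2 equiv), DMSO, rt; BnBr (1.0 equiv); then HCl (aq.)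
Reagents that add atoms: benzyl bromide, BrCc1ccccc1
Why: In the dianion the C2 phenoxide is stabilized by conjugation with and chelation to the formyl group, so the more nucleophilic C3 phenoxide takes the single equivalent of benzyl bromide; this is the established 3-O-selective alkylation of this catechol aldehyde.

Step 10
Reactants: 15 3-(benzyloxy)-2-hydroxybenzaldehyde
Product: 16 3-(benzyloxy)-2-methoxybenzaldehyde
Conditions: MeI, K2CO3, DMF, rt
Reagents that add atoms: iodomethane, CI
Why: Williamson methylation of the remaining ortho-formyl phenol.

Step 11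
Reactants: 16 3-(benzyloxy)-2-methoxybenzaldehyde
Product: 17 1-[3-(benzyloxy)-2-methoxyphenyl]prop-2-en-1-ol (racemic)
Conditions: CH2=CHMgBr (1.2 equiv), THF, −78 → 0 °C; then NH4Cl (aq.)
Reagents that add atoms: vinylmagnesium bromide, C=C[Mg]Br
Why: Grignard 1,2-addition to the aryl aldehyde; the carbinol centre is formed racemic and is destroyed in step 14.

Step 12
Reactants: 17 1-[3-(benzyloxy)-2-methoxyphenyl]prop-2-en-1-ol
Product: 18 1-(benzyloxy)-3-[1-(benzyloxy)prop-2-en-1-yl]-2-methoxybenzene (racemic)
Conditions: NaH, BnBr, Bu4NI (cat.), THF, 0 °C → rt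
Reagents that add atoms: benzyl bromide, BrCc1ccccc1
Why: Williamson benzylation of the secondary alkoxide; this benzyl group becomes the B4 oxygen substituent.

Step 13
Reactants: 18 1-(benzyloxy)-3-[1-(benzyloxy)prop-2-en-1-yl]-2-methoxybenzene
Product: 20 2-(benzyloxy)-2-[3-(benzyloxy)-2-methoxyphenyl]acetaldehyde (racemic), via secondary ozonide 19 (not isolated)
Conditions: O3, CH2Cl2, −78 °C (stopped at first excess); then Me2S, −78 °C → rt
Reagents that add atoms: ozone, [O-][O+]=O
Why: Ozonolysis with reductive work-up; the monosubstituted alkene reacts far faster than the arenes at −78 °C. The enolizable alpha-aryl-alpha-alkoxy aldehyde is used crude in step 14 without chromatography.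

Step 14
Reactants: 13 3,8-bis(benzyloxy)-1-methoxy-6-methyl-4-(prop-1-yn-1-yl)naphthalene; 20 2-(benzyloxy)-2-[3-(benzyloxy)-2-methoxyphenyl]acetaldehyde
Product: 21 3,8-bis(benzyloxy)-4-[4,6-bis(benzyloxy)-5-methoxy-2-methylnaphthalen-1-yl]-1-methoxy-6-methylnaphthalene
Conditions: TiCl4 (1.2 equiv), CH2Cl2, −78 → −20 °C; then NaHCO3 (aq.)
Reagents that add atoms: none
Why: Proposed new method: TiCl4 chelates the aldehyde and the alpha-benzyloxy oxygen of 20; the methyl-bearing alkyne carbon of 13 attacks the activated carbonyl (bond B2–B3) and leaves a vinyl cation at B1 that unit A stabilizes through its para A1 methoxy and ortho A3 benzyloxy groups, which fixes the alkyne orientation. The guaiacol ring captures this cation at B8a (bond B1–B8a) in a 6-endo Friedel–Crafts closure of ring R, with the B1=B2 double bond inside the new ring; B8a is the only free ortho position (B5 carries the methoxy group) and lies para to the B6 benzyloxy group. The resulting 1-benzyloxy-2-titanoxy-1,2-dihydronaphthalene should aromatize by ionization of the B3–O bond, which gives an allylic cation delocalized to the doubly benzylic B1, and loss of the B4 proton, so that the benzyloxy group stays at B4; arene 1,2-dihydrodiols dehydrate to 1-naphthols in the same direction. The closest known reaction is the TiCl4- or FeCl3-promoted [4+2] benzannulation of 2-arylacetaldehydes with aryl alkynes to 1-arylnaphthalenes; the new element is the alpha-alkoxy group that survives as a naphthyl ether. No stereocentre remains, since the B3 and B4 centres of the dihydronaphthalene are lost on aromatization and the hindered axis forms racemic. Low temperature is chosen to spare the four benzyl ethers; the selectivities needed (alkyne orientation, closure site, direction of aromatization) are all secured by the substrate.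

Step 15
Reactants: 21 3,8-bis(benzyloxy)-4-[4,6-bis(benzyloxy)-5-methoxy-2-methylnaphthalen-1-yl]-1-methoxy-6-methylnaphthalene
Product: 22 5-(4,6-dihydroxy-5-methoxy-2-methylnaphthalen-1-yl)-8-methoxy-3-methylnaphthalene-1,6-diol
Conditions: H2 (1 atm), Pd/C (10%), EtOAc/MeOH, rt; isolation under argon
Reagents that add atoms: none
Why: Hydrogenolysis of the four aryl benzyl ethers under neutral conditions should release the tetraol; methyl ethers and naphthalene rings are not touched at ambient pressure.

## Compound list

1 | 5-methylcyclohexane-1,3-dione | CC1CC(=O)CC(=O)C1 | starting material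
2 | 2,2,6-trimethyl-4H-1,3-dioxin-4-one | CC1=CC(=O)OC(C)(C)O1 | starting material
3 | 5-methyl-2-(3-oxobutanoyl)cyclohexane-1,3-dione (open-chain tetraketone, enolized, not isolated) | CC(=O)CC(=O)C1C(=O)CC(C)CC1=O | intermediate
4 | 2,7-dimethyl-7,8-dihydro-4H-chromene-4,5(6H)-dione (racemic) | CC1=CC(=O)C2=C(O1)CC(C)CC2=O | intermediate
5 | 6,8-dihydroxy-3-methyl-3,4-dihydronaphthalen-1(2H)-one (racemic) | O=C1CC(C)Cc2cc(O)cc(O)c12 | intermediate
6 | 6-(benzyloxy)-8-hydroxy-3-methyl-3,4-dihydronaphthalen-1(2H)-one (racemic) | O=C1CC(C)Cc2cc(OCc3ccccc3)cc(O)c12 | intermediate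
7 | 6-(benzyloxy)-8-methoxy-3-methyl-3,4-dihydronaphthalen-1(2H)-one (racemic) | O=C1CC(C)Cc2cc(OCc3ccccc3)cc(OC)c12 | intermediate
8 | 6-(benzyloxy)-8-methoxy-3-methyl-2-(phenylselanyl)-3,4-dihydronaphthalen-1(2H)-one (diastereomer mixture, not isolated) | O=C1C([Se]c3ccccc3)C(C)Cc2cc(OCc3ccccc3)cc(OC)c12 | intermediate
9 | 6-(benzyloxy)-8-methoxy-3-methylnaphthalen-1-ol | Oc1cc(C)cc2cc(OCc3ccccc3)cc(OC)c12 | intermediate
10 | 1,6-bis(benzyloxy)-8-methoxy-3-methylnaphthalene | COc1cc(OCc2ccccc2)cc2cc(C)cc(OCc3ccccc3)c12 | intermediate
11 | 3,8-bis(benzyloxy)-4-iodo-1-methoxy-6-methylnaphthalene | COc1cc(OCc2ccccc2)c(I)c2cc(C)cc(OCc3ccccc3)c12 | intermediate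
12 | propyne | CC#C | starting material
13 | 3,8-bis(benzyloxy)-1-methoxy-6-methyl-4-(prop-1-yn-1-yl)naphthalene | CC#Cc1c(OCc2ccccc2)cc(OC)c2c(OCc3ccccc3)cc(C)cc12 | intermediate
14 | 2,3-dihydroxybenzaldehyde | O=Cc1cccc(O)c1O | starting material
15 | 3-(benzyloxy)-2-hydroxybenzaldehyde | O=Cc1cccc(OCc2ccccc2)c1O | intermediate
16 | 3-(benzyloxy)-2-methoxybenzaldehyde | O=Cc1cccc(OCc2ccccc2)c1OC | intermediate
17 | 1-[3-(benzyloxy)-2-methoxyphenyl]prop-2-en-1-ol (racemic) | C=CC(O)c1cccc(OCc2ccccc2)c1OC | intermediate
18 | 1-(benzyloxy)-3-[1-(benzyloxy)prop-2-en-1-yl]-2-methoxybenzene (racemic) | C=CC(OCc1ccccc1)c1cccc(OCc2ccccc2)c1OC | intermediate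
19 | 3-{(benzyloxy)[3-(benzyloxy)-2-methoxyphenyl]methyl}-1,2,4-trioxolane (secondary ozonide, diastereomer mixture, not isolated) | C1OC(OO1)C(OCc1ccccc1)c1cccc(OCc2ccccc2)c1OC | intermediate
20 | 2-(benzyloxy)-2-[3-(benzyloxy)-2-methoxyphenyl]acetaldehyde (racemic) | O=CC(OCc1ccccc1)c1cccc(OCc2ccccc2)c1OC | intermediate
21 | 3,8-bis(benzyloxy)-4-[4,6-bis(benzyloxy)-5-methoxy-2-methylnaphthalen-1-yl]-1-methoxy-6-methylnaphthalene | COc1cc(OCc2ccccc2)c(-c2c(C)cc(OCc3ccccc3)c3c(OC)c(OCc4ccccc4)ccc23)c2cc(C)cc(OCc3ccccc3)c12 | intermediate
22 | 5-(4,6-dihydroxy-5-methoxy-2-methylnaphthalen-1-yl)-8-methoxy-3-methylnaphthalene-1,6-diol (4,5'-dimethoxy-2',7-dimethyl-[1,1'-binaphthalene]-2,4',5,6'-tetrol; no stereocentre, axis racemic) | COc1cc(O)c(-c2c(C)cc(O)c3c(OC)c(O)ccc23)c2cc(C)cc(O)c12 | target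

## Step count and least certain steps

Total: 15 steps. Longest linear sequence: 10 steps (steps 1 to 8, then 14 and 15); the aldehyde branch (steps 9 to 13) has 5 steps.

**Step 14 (key step, new method).**
- What may go wrong: ionization of the benzylic B4–O bond instead of the B3–O bond during aromatization, which would lose or shift the B4 oxygen. Lewis-acid cleavage of benzyl ethers, 1,5-hydride transfer from the A3 benzyl CH2 group to the vinyl cation, chloride capture of that cation, and enolization of the aldehyde before it is attacked are further risks. The alpha-alkoxy substituent has no direct precedent in this annulation.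
- Fallback (known chemistry, biaryl bond by cross-coupling): it sets out from aldehyde 16 and iodide 11 and comes back at 21.
  - Pinnick oxidation of 16 (NaClO2, NaH2PO4, 2-methylbut-2-ene) would give 3-(benzyloxy)-2-methoxybenzoic acid F1, and amide coupling with diethylamine would give 3-(benzyloxy)-N,N-diethyl-2-methoxybenzamide F2.
  - Amide-directed ortho-lithiation (s-BuLi, TMEDA, −78 °C), transmetalation with CuBr·SMe2 and allylation with 3-bromo-2-methylpropene would give 3-(benzyloxy)-N,N-diethyl-2-methoxy-6-(2-methylprop-2-en-1-yl)benzamide F3.
  - Anionic cyclization of F3 with MeLi, the established route to 3-methyl-1-naphthols, would give 7-(benzyloxy)-8-methoxy-3-methylnaphthalen-1-ol F4.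
  - para-Bromination with NBS would give 7-(benzyloxy)-4-bromo-8-methoxy-3-methylnaphthalen-1-ol F5, and benzylation would give 4,6-bis(benzyloxy)-1-bromo-5-methoxy-2-methylnaphthalene F6.
  - Bromine–lithium exchange (n-BuLi) and quenching with iPrOBpin would give 2-[4,6-bis(benzyloxy)-5-methoxy-2-methylnaphthalen-1-yl]-4,4,5,5-tetramethyl-1,3,2-dioxaborolane F7.
  - Suzuki–Miyaura coupling of F7 with 11 (Pd(OAc)2, SPhos, K3PO4, toluene/water, 100 °C) would then form the A4–B1 bond and return to 21.

**Step 2.**
- What may go wrong: hydroxide cleaves the acyl side chain (retro-Claisen) faster than the terminal carbanion closes the carbocycle, or the opened polyketone recloses to the pyranone on acidification.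
- Fallback: it sets out from tetraketone 3, isolated as its enol by stopping step 1 before the acid treatment, and comes back at 5. Treatment of 3 with LiN(iPr)2 (3.3 equiv) in THF would generate the trianion irreversibly and without hydroxide; its terminal carbanion closes the ring by aldol addition, and acidification dehydrates to 5. No compound outside the list is made (entry F0).

**Step 7.**
- What may go wrong: iodination at A5 or A2, or double iodination, because the second ring and the flanked beta site are also activated.
- Fallback: it sets out from 10 and comes back at 13, bypassing 11 and step 8, and uses a weaker and more discriminating electrophile.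
  - Vilsmeier–Haack formylation (POCl3, DMF) would give 2,5-bis(benzyloxy)-4-methoxy-7-methylnaphthalene-1-carbaldehyde F8.
  - Corey–Fuchs olefination (CBr4, PPh3) would give 3,8-bis(benzyloxy)-4-(2,2-dibromoethenyl)-1-methoxy-6-methylnaphthalene F9.
  - n-BuLi (2.2 equiv) would convert F9 into {[2,5-bis(benzyloxy)-4-methoxy-7-methylnaphthalen-1-yl]ethynyl}lithium F10, which is methylated in the same flask with MeI to give 13.

**Step 5.**
- What may go wrong: incomplete syn-elimination from the selenide diastereomer with selenium anti to the C3 hydrogen, and oxidation of the electron-rich naphthol by peroxide or selenium by-products.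
- Fallback: it sets out from 7 and comes back at 9. alpha-Bromination with PhNMe3Br3 in THF would give 6-(benzyloxy)-2-bromo-8-methoxy-3-methyl-3,4-dihydronaphthalen-1(2H)-one F11. Dehydrobromination with LiBr and Li2CO3 in DMF at 120 °C, which tolerates either diastereomer through enolization, would give 9 after tautomerization.

**Step 13.**
- What may go wrong: attack of ozone on the electron-rich rings or the benzylic C–H bonds, and enolization or air oxidation of the aldehyde during handling.
- Fallback: it sets out from 18 and comes back at 20. Dihydroxylation (OsO4 cat., NMO, acetone/water) would give 3-(benzyloxy)-3-[3-(benzyloxy)-2-methoxyphenyl]propane-1,2-diol F12, and glycol cleavage with NaIO4 immediately before step 14 would give 20.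

**Step 15.**
- What may go wrong: incomplete hydrogenolysis of the benzyl ethers next to the hindered axis, and air oxidation of the product during filtration.
- Fallback: it sets out from 21 and comes back at 22. Lewis-acid debenzylation with BCl3 and pentamethylbenzene as cation scavenger in CH2Cl2 at −78 °C should spare the methyl ethers. No compound outside the list is made (entry F0).

## Further compounds

F1 | step 14 | 3-(benzyloxy)-2-methoxybenzoic acid | OC(=O)c1cccc(OCc2ccccc2)c1OC
F2 | step 14 | 3-(benzyloxy)-N,N-diethyl-2-methoxybenzamide | CCN(CC)C(=O)c1cccc(OCc2ccccc2)c1OC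
F3 | step 14 | 3-(benzyloxy)-N,N-diethyl-2-methoxy-6-(2-methylprop-2-en-1-yl)benzamide | CCN(CC)C(=O)c1c(CC(C)=C)ccc(OCc2ccccc2)c1OC
F4 | step 14 | 7-(benzyloxy)-8-methoxy-3-methylnaphthalen-1-ol | Oc1cc(C)cc2ccc(OCc3ccccc3)c(OC)c12
F5 | step 14 | 7-(benzyloxy)-4-bromo-8-methoxy-3-methylnaphthalen-1-ol | Oc1cc(C)c(Br)c2ccc(OCc3ccccc3)c(OC)c12
F6 | step 14 | 4,6-bis(benzyloxy)-1-bromo-5-methoxy-2-methylnaphthalene | Cc1cc(OCc2ccccc2)c2c(OC)c(OCc3ccccc3)ccc2c1Br
F7 | step 14 | 2-[4,6-bis(benzyloxy)-5-methoxy-2-methylnaphthalen-1-yl]-4,4,5,5-tetramethyl-1,3,2-dioxaborolane | Cc1cc(OCc2ccccc2)c2c(OC)c(OCc3ccccc3)ccc2c1B1OC(C)(C)C(C)(C)O1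
F0 | step 2 | none | none
F8 | step 7 | 2,5-bis(benzyloxy)-4-methoxy-7-methylnaphthalene-1-carbaldehyde | O=Cc1c(OCc2ccccc2)cc(OC)c2c(OCc3ccccc3)cc(C)cc12
F9 | step 7 | 3,8-bis(benzyloxy)-4-(2,2-dibromoethenyl)-1-methoxy-6-methylnaphthalene | BrC(Br)=Cc1c(OCc2ccccc2)cc(OC)c2c(OCc3ccccc3)cc(C)cc12
F10 | step 7 | {[2,5-bis(benzyloxy)-4-methoxy-7-methylnaphthalen-1-yl]ethynyl}lithium | [Li]C#Cc1c(OCc2ccccc2)cc(OC)c2c(OCc3ccccc3)cc(C)cc12
F11 | step 5 | 6-(benzyloxy)-2-bromo-8-methoxy-3-methyl-3,4-dihydronaphthalen-1(2H)-one | O=C1C(Br)C(C)Cc2cc(OCc3ccccc3)cc(OC)c12
F12 | step 13 | 3-(benzyloxy)-3-[3-(benzyloxy)-2-methoxyphenyl]propane-1,2-diol | OCC(O)C(OCc1ccccc1)c1cccc(OCc2ccccc2)c1OC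
F0 | step 15 | none | none
A1 | alternative 1 | 5-[4,6-bis(benzyloxy)-5-methoxy-2-methylnaphthalen-1-yl]-6,8-dihydroxy-3-methyl-3,4-dihydronaphthalen-1(2H)-one (racemic) | O=C1CC(C)Cc2c1c(O)cc(O)c2-c1c(C)cc(OCc2ccccc2)c2c(OC)c(OCc3ccccc3)ccc12
A2 | alternative 1 | 2-{[4,6-bis(benzyloxy)-5-methoxy-2-methylnaphthalen-1-yl]methyl}-7-methyl-7,8-dihydro-4H-chromene-4,5(6H)-dione (racemic) | O=C1C=C(Cc2c(C)cc(OCc3ccccc3)c3c(OC)c(OCc4ccccc4)ccc23)OC2=C1C(=O)CC(C)C2
A3 | alternative 2 | methyl 2-[2-acetyl-3-(benzyloxy)-5-methylphenyl]-2-[4,6-bis(benzyloxy)-5-methoxy-2-methylnaphthalen-1-yl]acetate (racemic) | COC(=O)C(c1cc(C)cc(OCc2ccccc2)c1C(C)=O)c1c(C)cc(OCc2ccccc2)c2c(OC)c(OCc3ccccc3)ccc12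
A4 | alternative 2 | 3-(benzyloxy)-5-methyl-2-(trimethylsilyl)phenyl trifluoromethanesulfonate | Cc1cc(OCc2ccccc2)c([Si](C)(C)C)c(OS(=O)(=O)C(F)(F)F)c1
A5 | alternative 2 | methyl 2-[4,6-bis(benzyloxy)-5-methoxy-2-methylnaphthalen-1-yl]-3-oxobutanoate (racemic) | COC(=O)C(C(C)=O)c1c(C)cc(OCc2ccccc2)c2c(OC)c(OCc3ccccc3)ccc12
A6 | alternative 3 | 8-(benzyloxy)-4-[4,6-bis(benzyloxy)-5-methoxy-2-methylnaphthalen-1-yl]-6-methyl-3-[(triisopropylsilyl)oxy]naphthalen-1-ol | Oc1cc(O[Si](C(C)C)(C(C)C)C(C)C)c(-c2c(C)cc(OCc3ccccc3)c3c(OC)c(OCc4ccccc4)ccc23)c2cc(C)cc(OCc3ccccc3)c12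
A7 | alternative 3 | 5-(benzyloxy)-8-[4,6-bis(benzyloxy)-5-methoxy-2-methylnaphthalen-1-yl]-3-methylbicyclo[4.2.0]octa-1,3,5-trien-7-one (racemic) | O=C1C(c2c(C)cc(OCc3ccccc3)c3c(OC)c(OCc4ccccc4)ccc23)c2cc(C)cc(OCc3ccccc3)c12
A8 | alternative 3 | (ethynyloxy)tri(propan-2-yl)silane | C#CO[Si](C(C)C)(C(C)C)C(C)C
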